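The decalin is disconnected across ring B at C5–C10 and C8–C9 (steroid-type numbering; ring A = C1–C5/C10, ring B = C5–C10, side chain from C11). Read backwards, ring B is a cyclohexene adduct of a C5–C8 diene and a C9=C10 dienophile, and these two π systems are already joined by C1–C4 of ring A, which holds the C3 carbinol and the quaternary C4. One intramolecular Diels–Alder reaction therefore closes both rings and sets the trans fusion, with the pantolactone-derived C3 centre dictating absolute configuration. The precursor is an acyclic (2E,8E,10E)-trienal; the dienophile is carried as an enal so that a Lewis acid can drive this congested closure.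

Key step: step 12

Assumption: (E)-geranylacetone is bought as the single (E)-isomer; β denotes the decalin face that carries the C10 methyl group, α the opposite face.

Step 1
Reactants: 1 (R)-pantolactone
Product: 2 (3R)-3-(tert-butyldimethylsilyloxy)-4,4-dimethyloxolan-2-one
Conditions: t-BuMe2SiCl, imidazole, DMF, rt
Reagents that add atoms: tert-butyldimethylsilyl chloride, CC(C)(C)[Si](C)(C)Cl
Why: Imidazole-promoted silyl ether formation should protect the future C3 hydroxyl without touching the stereocentre.

Step 2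
Reactants: 2 silyl-protected pantolactone
Product: 3 (2R)-2-(tert-butyldimethylsilyloxy)-4-hydroxy-N-methoxy-N,3,3-trimethylbutanamide
Conditions: MeNH(OMe)·HCl, AlMe3, CH2Cl2, 0 °C → rt; aq. potassium sodium tartrate; crude used at once
Reagents that add atoms: N,O-dimethylhydroxylamine hydrochloride, CNOC.Cl
Why: Aluminium-amide aminolysis of the lactone (Weinreb amide formation) should open the ring at the acyl carbon and so tell the future C2 and C5 termini apart, the crude hydroxy amide being oxidised immediately because it can relactonise.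

Step 3
Reactants: 3 hydroxy Weinreb amide
Product: 4 (2R)-2-(tert-butyldimethylsilyloxy)-N-methoxy-N,3,3-trimethyl-4-oxobutanamide
Conditions: Dess–Martin periodinane, CH2Cl2, 0 °C → rt
Reagents that add atoms: none
Why: Dess–Martin oxidation of the neopentyl primary alcohol should give the non-enolisable C5 aldehyde under conditions that leave the silyl ether and the amide alone.

Step 4
Reactants: 4 aldehyde amide
Product: 5 (2R,4E)-2-(tert-butyldimethylsilyloxy)-5-iodo-N-methoxy-N,3,3-trimethylpent-4-enamide
Conditions: CrCl2, CHI3, THF, 0 °C → rt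
Reagents that add atoms: iodoform, IC(I)I
Why: Takai olefination of an α-quaternary aldehyde should give the (E)-iodoalkene C5=C6 selectively, since the bulky C4 group enforces the anti arrangement before elimination and the chromium reagent does not attack the amide.

Step 5
Reactants: 5 (E)-iodoalkene amide; 6 (E)-prop-1-en-1-ylboronic acid
Product: 7 (2R,4E,6E)-2-(tert-butyldimethylsilyloxy)-N-methoxy-N,3,3-trimethylocta-4,6-dienamide
Conditions: Pd(PPh3)4 (5 mol %), K2CO3, THF–H2O, 60 °C
Reagents that add atoms: none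
Why: Suzuki–Miyaura coupling of two alkenyl partners proceeds with retention at both double bonds, so the (E,E)-diene C5=C6–C7=C8 should form as one geometric isomer.

Step 6
Reactants: 7 dienyl Weinreb amide
Product: 8 (2R,4E,6E)-2-(tert-butyldimethylsilyloxy)-3,3-dimethylocta-4,6-dienal
Conditions: i-Bu2AlH, THF, −78 °C; aq. potassium sodium tartrate
Reagents that add atoms: none
Why: Hydride reduction of a Weinreb amide stops at the chelated hemiaminal, so the C2 aldehyde should be released on work-up without over-reduction or loss of configuration at C3.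

Step 7
Reactants: 8 α-silyloxy aldehyde
Product: 9 tert-butyl{[(3S,5E,7E)-4,4-dimethylnona-1,5,7-trien-3-yl]oxy}dimethylsilane
Conditions: Ph3PCH3Br, KN(SiMe3)2, THF, −78 → 0 °C
Reagents that add atoms: methyltriphenylphosphonium bromide, C[P+](c1ccccc1)(c1ccccc1)c1ccccc1.[Br-]
Why: Wittig methylenation with the small non-stabilised ylide at low temperature should form the C2=C1 alkene faster than the aldehyde can enolise, so C3 stays intact.

Step 8
Reactants: 10 ethyl acetoacetate
Product: 11 ethyl (2E)-3-(trifluoromethylsulfonyloxy)but-2-enoate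
Conditions: Tf2O, aq. Me4NOH, toluene, 0 °C → rt
Reagents that add atoms: trifluoromethanesulfonic anhydride, O=S(=O)(OS(=O)(=O)C(F)(F)F)C(F)(F)F
Why: O-Sulfonylation of the β-keto ester enolate with a non-chelating ammonium counter-ion (enol triflate formation) should go through the open enolate and so give the (E)-triflate, in which the leaving group is trans to the ester.

Step 9
Reactants: 9 triene silyl ether; 11 (E)-enol triflate
Product: 13 ethyl (2E,6S,8E,10E)-6-(tert-butyldimethylsilyloxy)-3,7,7-trimethyldodeca-2,8,10-trienoate, via alkyl-9-BBN borane 12 (not isolated)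
Conditions: 9-BBN, THF, rt; then 11, Pd(dppf)Cl2 (5 mol %), aq. K3PO4, THF–DMF, rt → 50 °C
Reagents that add atoms: none
Why: 9-BBN should hydroborate the monosubstituted alkene at its terminal carbon far faster than the internal conjugated diene, and the B-alkyl Suzuki–Miyaura coupling with the electron-poor enol triflate proceeds with retention, which fixes the (E)-trisubstituted C9=C10 bond that olefination of a methyl ketone would deliver as a mixture.

Step 10
Reactants: 13 trienoate
Product: 14 (2E,6S,8E,10E)-6-(tert-butyldimethylsilyloxy)-3,7,7-trimethyldodeca-2,8,10-trien-1-ol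
Conditions: i-Bu2AlH, CH2Cl2, −78 °C; aq. potassium sodium tartrate
Reagents that add atoms: none
Why: 1,2-Reduction of the enoate by the aluminium hydride should give the allylic alcohol without touching the diene, the silyl ether or the alkene geometry.

Step 11
Reactants: 14 allylic alcohol
Product: 15 (2E,6S,8E,10E)-6-(tert-butyldimethylsilyloxy)-3,7,7-trimethyldodeca-2,8,10-trienal
Conditions: MnO2, CH2Cl2, rt
Reagents that add atoms: none
Why: Allylic oxidation with MnO2 should give the (E)-enal without E/Z scrambling, providing a dienophile that a Lewis acid can activate strongly.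

Step 12
Reactants: 15 (2E,8E,10E)-trienal
Product: 16 3β-(tert-butyldimethylsilyloxy)-4,4,8β,10β-tetramethyl-trans-decal-6-ene-9β-carbaldehyde
Conditions: Me2AlCl (1.2 equiv), CH2Cl2 (0.02 M), −78 → −20 °C; aq. NaHCO3
Reagents that add atoms: none
Why: Me2AlCl binds the aldehyde oxygen and lowers the LUMO of the C9=C10 enal, which adds suprafacially to the s-cis C5=C6–C7=C8 diene in a concerted, asynchronous [4+2] cycloaddition whose more advanced bond is C5–C10. The closest known reaction type is the Lewis-acid-promoted type 1 intramolecular Diels–Alder reaction of (2E,8E,10E)-undeca-2,8,10-trienals and -trienoates, whose four-atom tether gives trans-fused octalins (a three-atom tether, as in deca-2,7,9-trienoates, would give hydrindenes and is the wrong model). Ring B closes as the new cyclohexene of the cycloaddition (bonds C5–C10 and C8–C9) and ring A closes in the same event as the six-membered tether ring C10–C1–C2–C3–C4–C5, fused to ring B with the tether exo. Suprafacial addition to the (E)-enal puts the C10 methyl cis to C11, the (E,E)-diene puts the C8 methyl cis to the C4–C5 bond, the endo position of the complexed formyl group gives the trans C5/C10 fusion with C11 cis to the C8 methyl, and the C3 silyloxy group, equatorial in the chair-like tether, selects the diene face and with it the absolute configuration of C5, C8, C9 and C10. The step needs endo and π-facial selectivity: the first is secured by the aluminium-bound carbonyl at low temperature, the second by the equatorial preference at C3, which the adjacent gem-dimethyl group weakens, so a separable minor diastereomer should be expected. The C4 gem-dimethyl group also folds the tether toward the reactive rotamer, and the β-methyl group, which cripples an ester dienophile, is tolerated by the aluminium-complexed enal because it stabilises the positive charge that builds up at C10.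

Step 13
Reactants: 16 octalin aldehyde
Product: 17 [3β-(tert-butyldimethylsilyloxy)-4,4,8β,10β-tetramethyl-trans-decal-6-en-9β-yl]methanol
Conditions: NaBH4, MeOH–THF, 0 °C
Reagents that add atoms: none
Why: Borohydride reduction should convert the hindered, epimerisable aldehyde into the stable C11 primary alcohol before the ring double bond is moved.

Step 14
Reactants: 17 Δ6 alcohol
Product: 18 [3β-(tert-butyldimethylsilyloxy)-4,4,8,10β-tetramethyl-trans-decal-7-en-9β-yl]methanol
Conditions: RhCl3·3H2O (10 mol %), EtOH, 75 °C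
Reagents that add atoms: none
Why: Rhodium-hydride olefin isomerisation (insertion on the open α face, then β-hydride elimination of the syn 8α-H) should move the cis-disubstituted C6=C7 bond to the trisubstituted C7=C8 position, which removes the 1,3-diaxial clash of the C8 and C10 methyl groups, and should stop there because a trisubstituted alkene inserts far more slowly.

Step 15
Reactants: 18 Δ7 alcohol
Product: 19 [3β-(tert-butyldimethylsilyloxy)-7α,8α-epoxy-4,4,8β,10β-tetramethyl-trans-decal-9β-yl]methanol
Conditions: mCPBA, NaHCO3, CH2Cl2, 0 °C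
Reagents that add atoms: 3-chloroperbenzoic acid, OOC(=O)c1cccc(Cl)c1
Why: Peracid (Prilezhaev) epoxidation of the trisubstituted alkene should occur from the α face, because the β face is screened by the axial C10 methyl group.

Step 16
Reactants: 19 7α,8α-epoxide
Product: 20 3β-(tert-butyldimethylsilyloxy)-9β-(hydroxymethyl)-4,4,8β,10β-tetramethyl-trans-decalin-8α-ol
Conditions: LiAlH4, THF, 65 °C
Reagents that add atoms: none
Why: Hydride opening of the trisubstituted epoxide by SN2 attack at the secondary carbon C7, anti to oxygen, leaves the C8–O bond untouched and should therefore give the tertiary 8α-alcohol with the 8β-methyl group.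

Step 17
Reactants: 20 8α,11-diol
Product: 21 3β-(tert-butyldimethylsilyloxy)-8α-(triethylsilyloxy)-9β-[(triethylsilyloxy)methyl]-4,4,8β,10β-tetramethyl-trans-decalin
Conditions: Et3SiOTf, 2,6-lutidine, CH2Cl2, −78 → 0 °C
Reagents that add atoms: triethylsilyl trifluoromethanesulfonate, CC[Si](CC)(CC)OS(=O)(=O)C(F)(F)F
Why: Silyl triflate silylation is strong enough to cap the tertiary C8 hydroxyl as well as the primary one, so that the later β-oxygenated aldehyde cannot undergo retro-aldol cleavage or dehydration.

Step 18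
Reactants: 21 bis(triethylsilyl) ether
Product: 22 3β-(tert-butyldimethylsilyloxy)-8α-(triethylsilyloxy)-4,4,8β,10β-tetramethyl-trans-decalin-9β-carbaldehyde
Conditions: (COCl)2, DMSO, CH2Cl2, −78 → −40 °C; Et3N, −78 → 0 °C
Reagents that add atoms: none
Why: Under Swern conditions a primary triethylsilyl ether is cleaved and oxidised in one operation while tertiary and hindered secondary silyl ethers are inert, so the C11 aldehyde should form with C8 and C3 still protected.

Step 19
Reactants: 22 C11 aldehyde
Product: 23 3β-(tert-butyldimethylsilyloxy)-8α-(triethylsilyloxy)-9β-vinyl-4,4,8β,10β-tetramethyl-trans-decalin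
Conditions: Ph3PCH3Br, KN(SiMe3)2, THF, 0 °C → rt
Reagents that add atoms: methyltriphenylphosphonium bromide, C[P+](c1ccccc1)(c1ccccc1)c1ccccc1.[Br-]
Why: Wittig methylenation of the hindered aldehyde with the small ylide should give the C11=C12 vinyl group, C9 staying equatorial and the β-silyloxy group being too poor a leaving group to be eliminated.

Step 20
Reactants: 24 (E)-geranylacetone
Product: 26 (5E)-6,10-dimethylundeca-5,9-dien-1-yne, via enol phosphate 25 (not isolated)
Conditions: LiN(i-Pr)2, THF, −78 °C; ClP(O)(OEt)2, −78 °C → rt; then LiN(i-Pr)2 (2.3 equiv), −78 °C → rt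
Reagents that add atoms: none
Why: Kinetic deprotonation on the methyl side, O-phosphorylation and base-induced elimination of the enol phosphate is the standard conversion of a methyl ketone into a terminal alkyne and should leave the trisubstituted alkenes untouched.

Step 21
Reactants: 26 dienyne
Product: 28 (1E,5E)-1-iodo-2,6,10-trimethylundeca-1,5,9-triene, via alkenylalane 27 (not isolated)
Conditions: AlMe3, Cp2ZrCl2 (25 mol %), CH2Cl2, 0 °C → rt; then I2, THF, −30 → 0 °C
Reagents that add atoms: trimethylaluminium, C[Al](C)C; iodine, II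
Why: Zirconium-catalysed methylalumination (Negishi carboalumination) adds methyl and aluminium syn across the terminal alkyne with aluminium on the terminal carbon, and iodinolysis with retention should give the (E)-iodoalkene that becomes C13=C14.

Step 22
Reactants: 28 iodotriene
Product: 29 (2E,6E,10E)-11-iodo-2,6,10-trimethylundeca-2,6,10-trien-1-ol
Conditions: SeO2 (30 mol %), t-BuOOH, salicylic acid (10 mol %), CH2Cl2, 0 °C → rt; stopped at partial conversion, 28 recycled
Reagents that add atoms: tert-butyl hydroperoxide, CC(C)(C)OO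
Why: Selenium dioxide allylic hydroxylation (ene reaction, then [2,3]-shift) prefers the (E)-methyl group of the terminal, most accessible trisubstituted alkene, so the (E)-allylic alcohol should form while the internal and iodine-bearing alkenes react more slowly.

Step 23
Reactants: 23 vinyl decalin; 29 iodo allylic alcohol
Product: 31 (2E,6E,10E)-13-[3β-(tert-butyldimethylsilyloxy)-8α-(triethylsilyloxy)-4,4,8β,10β-tetramethyl-trans-decal-9β-yl]-2,6,10-trimethyltrideca-2,6,10-trien-1-ol, via alkyl-9-BBN borane 30 (not isolated)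
Conditions: 9-BBN, THF, rt → 60 °C; then 29, Pd(dppf)Cl2 (10 mol %), AsPh3, Cs2CO3, DMF–THF–H2O, rt
Reagents that add atoms: none
Why: 9-BBN should add to the only unhindered alkene carbon, C12, and the B-alkyl Suzuki–Miyaura coupling of the primary alkylborane with the (E)-iodoalkene forms C12–C13 with retention of geometry and tolerates the free allylic alcohol and the silyl ethers.

Step 24
Reactants: 31 bis-silyl ether
Product: 32 (2E,6E,10E)-13-[3β,8α-dihydroxy-4,4,8β,10β-tetramethyl-trans-decal-9β-yl]-2,6,10-trimethyltrideca-2,6,10-trien-1-ol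
Conditions: Bu4NF, THF, 50 °C
Reagents that add atoms: none
Why: Fluoride-mediated desilylation should remove the C3 tert-butyldimethylsilyl and the C8 triethylsilyl groups in one operation under non-acidic conditions that spare the tertiary alcohol and the trisubstituted alkenes.

Compound list
1 | (R)-pantolactone, (3R)-3-hydroxy-4,4-dimethyloxolan-2-one | O=C1[C@H](O)C(C)(C)CO1 | starting material
2 | (3R)-3-(tert-butyldimethylsilyloxy)-4,4-dimethyloxolan-2-one | O=C1[C@H](O[Si](C)(C)C(C)(C)C)C(C)(C)CO1 | intermediate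
3 | (2R)-2-(tert-butyldimethylsilyloxy)-4-hydroxy-N-methoxy-N,3,3-trimethylbutanamide | CON(C)C(=O)[C@H](O[Si](C)(C)C(C)(C)C)C(C)(C)CO | intermediate
4 | (2R)-2-(tert-butyldimethylsilyloxy)-N-methoxy-N,3,3-trimethyl-4-oxobutanamide | CON(C)C(=O)[C@H](O[Si](C)(C)C(C)(C)C)C(C)(C)C=O | intermediate
5 | (2R,4E)-2-(tert-butyldimethylsilyloxy)-5-iodo-N-methoxy-N,3,3-trimethylpent-4-enamide | CON(C)C(=O)[C@H](O[Si](C)(C)C(C)(C)C)C(C)(C)/C=C/I | intermediate
6 | (E)-prop-1-en-1-ylboronic acid | C/C=C/B(O)O | starting material
7 | (2R,4E,6E)-2-(tert-butyldimethylsilyloxy)-N-methoxy-N,3,3-trimethylocta-4,6-dienamide | CON(C)C(=O)[C@H](O[Si](C)(C)C(C)(C)C)C(C)(C)/C=C/C=C/C | intermediate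
8 | (2R,4E,6E)-2-(tert-butyldimethylsilyloxy)-3,3-dimethylocta-4,6-dienal | O=C[C@H](O[Si](C)(C)C(C)(C)C)C(C)(C)/C=C/C=C/C | intermediate
9 | tert-butyl{[(3S,5E,7E)-4,4-dimethylnona-1,5,7-trien-3-yl]oxy}dimethylsilane | C=C[C@H](O[Si](C)(C)C(C)(C)C)C(C)(C)/C=C/C=C/C | intermediate
10 | ethyl acetoacetate | CCOC(=O)CC(C)=O | starting material
11 | ethyl (2E)-3-(trifluoromethylsulfonyloxy)but-2-enoate | CCOC(=O)/C=C(\C)OS(=O)(=O)C(F)(F)F | intermediate
12 | 9-[(3S,5E,7E)-3-(tert-butyldimethylsilyloxy)-4,4-dimethylnona-5,7-dien-1-yl]-9-borabicyclo[3.3.1]nonane | B1(CC[C@H](O[Si](C)(C)C(C)(C)C)C(C)(C)/C=C/C=C/C)C2CCCC1CCC2 | intermediate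
13 | ethyl (2E,6S,8E,10E)-6-(tert-butyldimethylsilyloxy)-3,7,7-trimethyldodeca-2,8,10-trienoate | CCOC(=O)/C=C(\C)CC[C@H](O[Si](C)(C)C(C)(C)C)C(C)(C)/C=C/C=C/C | intermediate
14 | (2E,6S,8E,10E)-6-(tert-butyldimethylsilyloxy)-3,7,7-trimethyldodeca-2,8,10-trien-1-ol | OC/C=C(\C)CC[C@H](O[Si](C)(C)C(C)(C)C)C(C)(C)/C=C/C=C/C | intermediate
15 | (2E,6S,8E,10E)-6-(tert-butyldimethylsilyloxy)-3,7,7-trimethyldodeca-2,8,10-trienal | O=C/C=C(\C)CC[C@H](O[Si](C)(C)C(C)(C)C)C(C)(C)/C=C/C=C/C | intermediate
16 | 3β-(tert-butyldimethylsilyloxy)-4,4,8β,10β-tetramethyl-trans-decal-6-ene-9β-carbaldehyde (5α-H, 8α-H, 9α-H; aldehyde carbon is C11) | O=C[C@@H]1[C@@]2(C)CC[C@H](O[Si](C)(C)C(C)(C)C)C(C)(C)[C@@H]2C=C[C@@H]1C | intermediate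
17 | [3β-(tert-butyldimethylsilyloxy)-4,4,8β,10β-tetramethyl-trans-decal-6-en-9β-yl]methanol | OC[C@@H]1[C@@]2(C)CC[C@H](O[Si](C)(C)C(C)(C)C)C(C)(C)[C@@H]2C=C[C@@H]1C | intermediate
18 | [3β-(tert-butyldimethylsilyloxy)-4,4,8,10β-tetramethyl-trans-decal-7-en-9β-yl]methanol (5α-H, 9α-H) | OC[C@@H]1[C@@]2(C)CC[C@H](O[Si](C)(C)C(C)(C)C)C(C)(C)[C@@H]2CC=C1C | intermediate
19 | [3β-(tert-butyldimethylsilyloxy)-7α,8α-epoxy-4,4,8β,10β-tetramethyl-trans-decal-9β-yl]methanol | OC[C@@H]1[C@@]2(C)CC[C@H](O[Si](C)(C)C(C)(C)C)C(C)(C)[C@@H]2C[C@H]3O[C@@]13C | intermediate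
20 | 3β-(tert-butyldimethylsilyloxy)-9β-(hydroxymethyl)-4,4,8β,10β-tetramethyl-trans-decalin-8α-ol | OC[C@@H]1[C@@]2(C)CC[C@H](O[Si](C)(C)C(C)(C)C)C(C)(C)[C@@H]2CC[C@@]1(C)O | intermediate
21 | 3β-(tert-butyldimethylsilyloxy)-8α-(triethylsilyloxy)-9β-[(triethylsilyloxy)methyl]-4,4,8β,10β-tetramethyl-trans-decalin | CC[Si](CC)(CC)OC[C@@H]1[C@@]2(C)CC[C@H](O[Si](C)(C)C(C)(C)C)C(C)(C)[C@@H]2CC[C@@]1(C)O[Si](CC)(CC)CC | intermediate
22 | 3β-(tert-butyldimethylsilyloxy)-8α-(triethylsilyloxy)-4,4,8β,10β-tetramethyl-trans-decalin-9β-carbaldehyde | O=C[C@@H]1[C@@]2(C)CC[C@H](O[Si](C)(C)C(C)(C)C)C(C)(C)[C@@H]2CC[C@@]1(C)O[Si](CC)(CC)CC | intermediate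
23 | 3β-(tert-butyldimethylsilyloxy)-8α-(triethylsilyloxy)-9β-vinyl-4,4,8β,10β-tetramethyl-trans-decalin | C=C[C@@H]1[C@@]2(C)CC[C@H](O[Si](C)(C)C(C)(C)C)C(C)(C)[C@@H]2CC[C@@]1(C)O[Si](CC)(CC)CC | intermediate
24 | (E)-geranylacetone, (5E)-6,10-dimethylundeca-5,9-dien-2-one | CC(C)=CCC/C(C)=C/CCC(C)=O | starting material
25 | diethyl (5E)-6,10-dimethylundeca-1,5,9-trien-2-yl phosphate | CC(C)=CCC/C(C)=C/CCC(=C)OP(=O)(OCC)OCC | intermediate
26 | (5E)-6,10-dimethylundeca-5,9-dien-1-yne | CC(C)=CCC/C(C)=C/CCC#C | intermediate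
27 | dimethyl[(1E,5E)-2,6,10-trimethylundeca-1,5,9-trien-1-yl]alumane | CC(C)=CCC/C(C)=C/CC/C(C)=C/[Al](C)C | intermediate
28 | (1E,5E)-1-iodo-2,6,10-trimethylundeca-1,5,9-triene | CC(C)=CCC/C(C)=C/CC/C(C)=C/I | intermediate
29 | (2E,6E,10E)-11-iodo-2,6,10-trimethylundeca-2,6,10-trien-1-ol | C/C(=C\CC/C(C)=C/CC/C(C)=C/I)CO | intermediate
30 | 9-{2-[3β-(tert-butyldimethylsilyloxy)-8α-(triethylsilyloxy)-4,4,8β,10β-tetramethyl-trans-decal-9β-yl]ethyl}-9-borabicyclo[3.3.1]nonane | B1(CC[C@@H]2[C@@]3(C)CC[C@H](O[Si](C)(C)C(C)(C)C)C(C)(C)[C@@H]3CC[C@@]2(C)O[Si](CC)(CC)CC)C4CCCC1CCC4 | intermediate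
31 | (2E,6E,10E)-13-[3β-(tert-butyldimethylsilyloxy)-8α-(triethylsilyloxy)-4,4,8β,10β-tetramethyl-trans-decal-9β-yl]-2,6,10-trimethyltrideca-2,6,10-trien-1-ol | C/C(=C\CC/C(C)=C/CC/C(C)=C/CC[C@@H]1[C@@]2(C)CC[C@H](O[Si](C)(C)C(C)(C)C)C(C)(C)[C@@H]2CC[C@@]1(C)O[Si](CC)(CC)CC)CO | intermediate
32 | CNP0200414.2, (2E,6E,10E)-13-[3β,8α-dihydroxy-4,4,8β,10β-tetramethyl-trans-decal-9β-yl]-2,6,10-trimethyltrideca-2,6,10-trien-1-ol | C/C(=C\CC/C(C)=C/CC/C(C)=C/CC[C@@H]1[C@@]2(C)CC[C@H](O)C(C)(C)[C@@H]2CC[C@@]1(C)O)CO | target

Total step count: 24. Longest linear sequence: 20 steps from (R)-pantolactone (steps 1–7, 9–19, 23, 24).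

Steps most likely to fail

Step 12 (cycloaddition). The aluminium-bound enal may rotate about C9=C10 or the diene may be ionised before ring closure, which would erode the trans fusion or cost the silyl ether. The facial bias from C3 may also prove too weak. The fallback drops the Lewis acid and cyclises the neutral ester, which cannot scramble its geometry. It sets out from 13, which is heated in degassed toluene (0.01 M, BHT, sealed tube, about 180 °C) to give ethyl 3β-(tert-butyldimethylsilyloxy)-4,4,8β,10β-tetramethyl-trans-decal-6-ene-9β-carboxylate F1. LiAlH4 in THF then reduces it to alcohol 17, where the route is rejoined; steps 10, 11 and 13 are skipped.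

Step 14 (olefin migration). The hydride catalyst may walk the double bond toward C5 instead of C8, or past C8 into the C8=C9 position, and the acidic medium may strip the silyl ether. The fallback leaves the olefin where it is and oxidises C8 directly. It sets out from 17, which is acetylated (Ac2O, pyridine, DMAP) to [3β-(tert-butyldimethylsilyloxy)-4,4,8β,10β-tetramethyl-trans-decal-6-en-9β-yl]methyl acetate F2. Hydrogenation (H2, Pd/C, EtOAc) gives [3β-(tert-butyldimethylsilyloxy)-4,4,8β,10β-tetramethyl-trans-decal-9β-yl]methyl acetate F3, which keeps the equatorial 8α-H. Methyl(trifluoromethyl)dioxirane (CH2Cl2, −20 °C) should hydroxylate this tertiary C–H bond with retention, giving [3β-(tert-butyldimethylsilyloxy)-8α-hydroxy-4,4,8β,10β-tetramethyl-trans-decal-9β-yl]methyl acetate F4. The acetate deactivates C9–H, and C5–H is buried between two quaternary carbons. K2CO3 in MeOH then gives diol 20, where the route is rejoined.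

Step 9 (hydroboration and coupling). 9-BBN may attack the diene as well as the terminal alkene, or the aqueous base may hydrolyse the β-triflyloxy enoate before it couples. The fallback builds the dienophile arm by carbonyl chemistry and sets out from aldehyde 8. Wittig reaction with 1-(triphenylphosphoranylidene)propan-2-one (toluene, 80 °C) gives (3E,5S,7E,9E)-5-(tert-butyldimethylsilyloxy)-6,6-dimethylundeca-3,7,9-trien-2-one F5. Conjugate reduction with [(Ph3P)CuH]6 (benzene, rt) gives (5S,7E,9E)-5-(tert-butyldimethylsilyloxy)-6,6-dimethylundeca-7,9-dien-2-one F6 without touching the diene. Horner–Wadsworth–Emmons reaction with triethyl phosphonoacetate (NaH, THF) then returns to 13 after the (Z)-isomer is removed by chromatography; steps 7 and 8 are not needed.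

Further compounds
F1 | step 12 | ethyl 3β-(tert-butyldimethylsilyloxy)-4,4,8β,10β-tetramethyl-trans-decal-6-ene-9β-carboxylate | CCOC(=O)[C@@H]1[C@@]2(C)CC[C@H](O[Si](C)(C)C(C)(C)C)C(C)(C)[C@@H]2C=C[C@@H]1C
F2 | step 14 | [3β-(tert-butyldimethylsilyloxy)-4,4,8β,10β-tetramethyl-trans-decal-6-en-9β-yl]methyl acetate | CC(=O)OC[C@@H]1[C@@]2(C)CC[C@H](O[Si](C)(C)C(C)(C)C)C(C)(C)[C@@H]2C=C[C@@H]1C
F3 | step 14 | [3β-(tert-butyldimethylsilyloxy)-4,4,8β,10β-tetramethyl-trans-decal-9β-yl]methyl acetate | CC(=O)OC[C@@H]1[C@@]2(C)CC[C@H](O[Si](C)(C)C(C)(C)C)C(C)(C)[C@@H]2CC[C@@H]1C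
F4 | step 14 | [3β-(tert-butyldimethylsilyloxy)-8α-hydroxy-4,4,8β,10β-tetramethyl-trans-decal-9β-yl]methyl acetate | CC(=O)OC[C@@H]1[C@@]2(C)CC[C@H](O[Si](C)(C)C(C)(C)C)C(C)(C)[C@@H]2CC[C@@]1(C)O
F5 | step 9 | (3E,5S,7E,9E)-5-(tert-butyldimethylsilyloxy)-6,6-dimethylundeca-3,7,9-trien-2-one | CC(=O)/C=C/[C@H](O[Si](C)(C)C(C)(C)C)C(C)(C)/C=C/C=C/C
F6 | step 9 | (5S,7E,9E)-5-(tert-butyldimethylsilyloxy)-6,6-dimethylundeca-7,9-dien-2-one | CC(=O)CC[C@H](O[Si](C)(C)C(C)(C)C)C(C)(C)/C=C/C=C/C
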